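**Plan**
Retrosynthetic cuts: the palmitate C–O bond; the oxolane O–C(quaternary) bond, together with the oxirane CH2 and the dienyl group on a former lactone carbonyl; the C10–C10a bond of the cyclononene (lactone α-carbon to CH2–I); the lactone β-carbon–alkenyl bond; the Z-alkene.
Enabling feature: the two ring-fusion carbons are Cα and Cβ of a γ-butanolide whose carbonyl carbon is the later quaternary ether carbon, so a β-alkenyl butanolide carrying the seven-carbon arm can shut the nine-membered ring at Cα.
Forward order: citramalate-derived aldehyde plus a C4 ylide, borylation, conjugate addition to furanone (lactone ring first), enolate alkylation (carbocycle second), then dienyl ketone, oxirane and Pd ring closure (oxolane last), then the ester.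
Stereochemistry: carbinol centre from (S)-citramalic acid; lactone β-centre from Rh/(R)-BINAP; ring-fusion α-centre from the alkylation (trans, correctable by equilibration); quaternary ether carbon from Felkin–Anh ylide addition relayed with retention by palladium; Z-alkene from a salt-free Wittig reaction, E-diene from a Takai iodide.

Key step: step 13

Remark: 22 is written as the open hydroxy ketone; it will equilibrate with its five-membered cyclic hemiketal, and the silylation in step 16 draws both forms to 23.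

Step 1
Reactants: 1 (S)-citramalic acid
Product: 2 (2S)-2-methylbutane-1,2,4-triol
Conditions: BH3·SMe2, B(OMe)3, THF, 0 °C → rt; MeOH quench
Reagents that add atoms: none
Why: Borane reduction of both carboxylic acids (trimethyl borate speeds reduction and work-up) leaves the tertiary carbinol, the only stereocentre, untouched.

Step 2
Reactants: 2 (2S)-2-methylbutane-1,2,4-triol
Product: 3 2-[(4S)-2,2,4-trimethyl-1,3-dioxolan-4-yl]ethan-1-ol
Conditions: Me2C(OMe)2, TsOH (cat.), CH2Cl2, rt
Reagents that add atoms: 2,2-dimethoxypropane, COC(C)(C)OC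
Why: Acid-catalysed transacetalisation gives the five-membered 1,2-acetonide under thermodynamic control, because the six-membered alternative through the tertiary and the distal hydroxyl would carry a syn-axial methyl pair, so the distal primary alcohol stays free.

Step 3
Reactants: 3 2-[(4S)-2,2,4-trimethyl-1,3-dioxolan-4-yl]ethan-1-ol
Product: 4 (4S)-4-(2-chloroethyl)-2,2,4-trimethyl-1,3-dioxolane
Conditions: PPh3, NCS, CH2Cl2, 0 °C → rt
Reagents that add atoms: N-chlorosuccinimide, O=C1CCC(=O)N1Cl
Why: Appel-type deoxychlorination (alkoxyphosphonium, SN2 by chloride) turns the only free hydroxyl into a primary chloride under neutral conditions that spare the acetonide, and the chloride is a spectator until it is exchanged for iodide in step 12.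

Step 4
Reactants: 4 (4S)-4-(2-chloroethyl)-2,2,4-trimethyl-1,3-dioxolane
Product: 5 (2S)-4-chloro-2-methylbutane-1,2-diol
Conditions: AcOH–H2O 4:1, 40 °C
Reagents that add atoms: none
Why: Mild aqueous acid hydrolysis of the acetonide frees the 1,2-diol without touching the primary chloride or the stereocentre.

Step 5
Reactants: 5 (2S)-4-chloro-2-methylbutane-1,2-diol
Product: 6 (2S)-4-chloro-2-methyl-1,2-bis(triethylsilyloxy)butane
Conditions: TESOTf, 2,6-lutidine, CH2Cl2, −78 → 0 °C
Reagents that add atoms: triethylsilyl trifluoromethanesulfonate, CC[Si](CC)(CC)OS(=O)(=O)C(F)(F)F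
Why: A silyl triflate with a hindered pyridine base silylates both the primary and the tertiary hydroxyl (silyl ether formation), which protects the carbinol for the whole route and prevents ring closure of the chloro diol.

Step 6
Reactants: 6 (2S)-4-chloro-2-methyl-1,2-bis(triethylsilyloxy)butane
Product: 7 (2S)-4-chloro-2-methyl-2-(triethylsilyloxy)butanal
Conditions: (COCl)2, DMSO, CH2Cl2, −78 → −30 °C; Et3N, −78 °C → rt
Reagents that add atoms: none
Why: Under Swern conditions the activated sulfoxide cleaves the unhindered primary triethylsilyl ether and oxidises that position directly to the aldehyde while the tertiary silyl ether survives, and the product cannot epimerise because its α-carbon carries no hydrogen.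

Step 7
Reactants: 8 3-bromobut-3-en-1-ol
Product: 9 2,4-dibromobut-1-ene
Conditions: CBr4, PPh3, CH2Cl2, 0 °C
Reagents that add atoms: carbon tetrabromide, BrC(Br)(Br)Br
Why: Appel bromination converts the primary alcohol into the bromide by SN2 at carbon and leaves the vinyl bromide alone.

Step 8
Reactants: 9 2,4-dibromobut-1-ene
Product: 10 (3-bromobut-3-en-1-yl)triphenylphosphonium bromide
Conditions: PPh3, MeCN, reflux
Reagents that add atoms: triphenylphosphine, c1ccc(cc1)P(c1ccccc1)c1ccccc1
Why: SN2 quaternisation of triphenylphosphine occurs only at the primary alkyl bromide, since the vinylic C–Br bond is inert to the phosphine.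

Step 9
Reactants: 10 (3-bromobut-3-en-1-yl)triphenylphosphonium bromide; 7 (2S)-4-chloro-2-methyl-2-(triethylsilyloxy)butanal
Product: 12 (4Z,6S)-2-bromo-8-chloro-6-methyl-6-(triethylsilyloxy)octa-1,4-diene, via phosphonium ylide 11 (not isolated)
Conditions: NaHMDS, THF, −78 °C; then 7, −78 °C → rt
Reagents that add atoms: none
Why: Wittig olefination with a non-stabilised ylide made with a lithium-free amide base proceeds through the kinetically favoured cis-oxaphosphetane and gives the Z-alkene, while the non-enolisable aldehyde keeps its configuration and the alkyl chloride and vinyl bromide are not touched at low temperature.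

Step 10
Reactants: 12 (4Z,6S)-2-bromo-8-chloro-6-methyl-6-(triethylsilyloxy)octa-1,4-diene
Product: 13 2-[(4Z,6S)-8-chloro-6-methyl-6-(triethylsilyloxy)octa-1,4-dien-2-yl]-4,4,5,5-tetramethyl-1,3,2-dioxaborolane
Conditions: B2pin2, PdCl2(PPh3)2 (3 mol %), PPh3, KOPh, toluene, 50 °C
Reagents that add atoms: bis(pinacolato)diboron, CC1(C)OB(OC1(C)C)B1OC(C)(C)C(C)(C)O1
Why: In this Miyaura borylation Pd(0) inserts only into the vinylic C–Br bond and phenoxide-assisted transmetalation with the diboron reagent gives the 1,1-disubstituted alkenyl pinacol boronate with the skipped diene and the alkyl chloride intact.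

Step 11
Reactants: 13 2-[(4Z,6S)-8-chloro-6-methyl-6-(triethylsilyloxy)octa-1,4-dien-2-yl]-4,4,5,5-tetramethyl-1,3,2-dioxaborolane; 14 furan-2(5H)-one
Product: 15 (4R)-4-[(4Z,6S)-8-chloro-6-methyl-6-(triethylsilyloxy)octa-1,4-dien-2-yl]oxolan-2-one
Conditions: [Rh(OH)((R)-BINAP)]2 (3 mol % Rh), dioxane–H2O 10:1, 40 °C; 14 in excess
Reagents that add atoms: none
Why: In this rhodium-catalysed asymmetric conjugate addition of an alkenylboron reagent (Hayashi–Miyaura reaction), transmetalation to Rh–OH, enantioface-selective insertion of the butenolide C=C and hydrolysis of the rhodium enolate set the lactone β-stereocentre as (R) under control of (R)-BINAP, the ligand antipode indicated by the established model for cyclic enones and unsaturated lactones, and the base-free medium spares lactone, silyl ether and chloride.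

Step 12
Reactants: 15 (4R)-4-[(4Z,6S)-8-chloro-6-methyl-6-(triethylsilyloxy)octa-1,4-dien-2-yl]oxolan-2-one
Product: 16 (4R)-4-[(4Z,6S)-8-iodo-6-methyl-6-(triethylsilyloxy)octa-1,4-dien-2-yl]oxolan-2-one
Conditions: NaI, NaHCO3 (trace), butanone, 70 °C, dark
Reagents that add atoms: sodium iodide, [Na+].[I-]
Why: Finkelstein halide exchange (SN2, driven by precipitation of NaCl) converts the unhindered primary chloride into the iodide needed for ring closure without affecting lactone, silyl ether or alkenes.

Step 13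
Reactants: 16 (4R)-4-[(4Z,6S)-8-iodo-6-methyl-6-(triethylsilyloxy)octa-1,4-dien-2-yl]oxolan-2-one
Product: 18 (3aR,6Z,8S,10aS)-8-methyl-4-methylidene-8-(triethylsilyloxy)-3,3a,4,5,8,9,10,10a-octahydro-1H-cyclonona[c]furan-1-one (trans-fused), via lithium enolate 17 (not isolated)
Conditions: LiHMDS (1.3 equiv), THF–DMPU 10:1, −40 → −10 °C; 16 added by syringe pump (final ≤ 0.003 M)
Reagents that add atoms: none
Why: LiHMDS removes an α-proton of the lactone to give lithium enolate 17, whose α-carbon displaces the primary iodide at the end of the arm by SN2, which is the known intramolecular alkylation of ester and lactone enolates carried here to a medium ring. The closure is 9-exo-tet and forms the C10–C10a bond of the carbocycle; slow addition at high dilution keeps the enolate concentration low so that ring closure should outrun dimerisation and Claisen-type self-condensation. The entropic cost is lowered by the Z-alkene, the 1,1-disubstituted alkene and the fully substituted silyloxy carbon, which stiffen the tether, bend it back towards the lactone and remove transannular hydrogens. The new stereocentre at the α-carbon is governed by the existing β-centre: C-alkylation anti to the β-substituent gives the trans ring fusion, and because this centre stays α to the carbonyl any cis-fused material can be equilibrated with DBU towards the trans arrangement that α,β-disubstituted butanolides prefer. The step needs C- over O-alkylation and substitution over E2 loss of HI, which the soft primary iodide, the lithium enolate in THF–DMPU and the low temperature should secure, and the tertiary alcohol is kept as its silyl ether so that no alkoxide can close an oxetane on the iodide.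

Step 14
Reactants: 19 3-methylbut-2-enal
Product: 20 (1E)-1-iodo-4-methylpenta-1,3-diene
Conditions: CHI3, CrCl2, THF–dioxane, 0 °C
Reagents that add atoms: iodoform, IC(I)I
Why: Takai olefination (gem-dichromium carbenoid from iodoform and CrCl2) converts the enal into the alkenyl iodide, and elimination from the less crowded adduct sets the E geometry.

Step 15
Reactants: 20 (1E)-1-iodo-4-methylpenta-1,3-diene; 18 (3aR,6Z,8S,10aS)-8-methyl-4-methylidene-8-(triethylsilyloxy)-3,3a,4,5,8,9,10,10a-octahydro-1H-cyclonona[c]furan-1-one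
Product: 22 (2E)-1-[(1S,2R,5Z,7S)-2-(hydroxymethyl)-7-methyl-3-methylidene-7-(triethylsilyloxy)cyclonon-5-en-1-yl]-5-methylhexa-2,4-dien-1-one, via dienyllithium 21 (not isolated)
Conditions: t-BuLi (2 equiv), Et2O, −78 °C; then 18, THF, −78 °C; sat. aq NH4Cl
Reagents that add atoms: none
Why: Iodine–lithium exchange proceeds with retention of the E geometry and the dienyllithium adds once to the lactone carbonyl (1,2-addition of an organolithium to a lactone) because the lithium hemiketal alkoxide persists at −78 °C until the quench, so no second addition occurs and no stereocentre is touched.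

Step 16
Reactants: 22 (2E)-1-[(1S,2R,5Z,7S)-2-(hydroxymethyl)-7-methyl-3-methylidene-7-(triethylsilyloxy)cyclonon-5-en-1-yl]-5-methylhexa-2,4-dien-1-one
Product: 23 (2E)-5-methyl-1-[(1S,2R,5Z,7S)-7-methyl-3-methylidene-7-(triethylsilyloxy)-2-[(triethylsilyloxy)methyl]cyclonon-5-en-1-yl]hexa-2,4-dien-1-one
Conditions: TESCl, imidazole, CH2Cl2, 0 °C
Reagents that add atoms: chlorotriethylsilane, CC[Si](Cl)(CC)CC
Why: Silylation of the primary hydroxyl of the open form (silyl ether formation) drains the hemiketal equilibrium, fixes the compound as the free dienone and removes the alkoxide that would otherwise attack the oxirane made next.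

Step 17
Reactants: 23 (2E)-5-methyl-1-[(1S,2R,5Z,7S)-7-methyl-3-methylidene-7-(triethylsilyloxy)-2-[(triethylsilyloxy)methyl]cyclonon-5-en-1-yl]hexa-2,4-dien-1-one
Product: 24 (2R)-2-[(1S,2R,5Z,7S)-7-methyl-3-methylidene-7-(triethylsilyloxy)-2-[(triethylsilyloxy)methyl]cyclonon-5-en-1-yl]-2-[(1E)-4-methylpenta-1,3-dien-1-yl]oxirane
Conditions: Me3S+ I−, n-BuLi, THF, −10 °C; then 23, −20 → 0 °C
Reagents that add atoms: trimethylsulfonium iodide, C[S+](C)C.[I-]
Why: In this Corey–Chaykovsky epoxidation the sulfonium methylide adds irreversibly and 1,2 to the dienone and the betaine closes to the oxirane, with Felkin–Anh control from the adjacent ring stereocentre (the branched ring carbon bearing the silyloxymethyl group anti to the incoming methylene, attack past the small hydrogen) expected to give the (R)-oxirane.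

Step 18
Reactants: 24 (2R)-2-[(1S,2R,5Z,7S)-7-methyl-3-methylidene-7-(triethylsilyloxy)-2-[(triethylsilyloxy)methyl]cyclonon-5-en-1-yl]-2-[(1E)-4-methylpenta-1,3-dien-1-yl]oxirane
Product: 25 (2R)-2-[(1S,2R,5Z,7S)-2-(hydroxymethyl)-7-methyl-3-methylidene-7-(triethylsilyloxy)cyclonon-5-en-1-yl]-2-[(1E)-4-methylpenta-1,3-dien-1-yl]oxirane
Conditions: TBAF, AcOH (1:1), THF, 0 °C
Reagents that add atoms: none
Why: Acetic acid-buffered fluoride cleaves the primary triethylsilyl ether much faster than the hindered tertiary one (selective desilylation), and the near-neutral medium should leave the acid- and base-sensitive dienyl oxirane closed.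

Step 19
Reactants: 25 (2R)-2-[(1S,2R,5Z,7S)-2-(hydroxymethyl)-7-methyl-3-methylidene-7-(triethylsilyloxy)cyclonon-5-en-1-yl]-2-[(1E)-4-methylpenta-1,3-dien-1-yl]oxirane
Product: 27 (1R,3aR,6Z,8S,10aS)-1-(hydroxymethyl)-8-methyl-4-methylidene-1-[(1E)-4-methylpenta-1,3-dien-1-yl]-3,3a,4,5,8,9,10,10a-octahydro-1H-cyclonona[c]furan-8-ol, via silyl-protected oxolane alcohol 26 (not isolated)
Conditions: Pd(PPh3)4 (5 mol %), THF, 0 °C → rt; then TBAF, rt
Reagents that add atoms: none
Why: In this palladium-catalysed allylic etherification of a vinyl epoxide, Pd(0) opens the dienyl oxirane with inversion to an η3-allyl complex whose proximal, fully substituted terminus is attacked anti to the metal by the tethered primary alkoxide in a 5-exo closure, so two inversions carry the oxirane configuration into the quaternary ether carbon with the E-diene retained, and the fluoride added afterwards removes the tertiary silyl ether.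

Step 20
Reactants: 27 (1R,3aR,6Z,8S,10aS)-1-(hydroxymethyl)-8-methyl-4-methylidene-1-[(1E)-4-methylpenta-1,3-dien-1-yl]-3,3a,4,5,8,9,10,10a-octahydro-1H-cyclonona[c]furan-8-ol
Product: 28 [(1R,3aR,6Z,8S,10aS)-8-hydroxy-8-methyl-4-methylidene-1-[(1E)-4-methylpenta-1,3-dien-1-yl]-3,3a,4,5,8,9,10,10a-octahydro-1H-cyclonona[c]furan-1-yl]methyl hexadecanoate
Conditions: C15H31COCl, pyridine, DMAP (cat.), CH2Cl2, 0 °C
Reagents that add atoms: hexadecanoyl chloride, CCCCCCCCCCCCCCCC(=O)Cl
Why: DMAP-catalysed acylation with the acid chloride esterifies only the primary alcohol, since the tertiary allylic hydroxyl is far too hindered to react at 0 °C.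

**Compound list**
1 | (S)-citramalic acid | OC(=O)[C@@](C)(O)CC(=O)O | starting material
2 | (2S)-2-methylbutane-1,2,4-triol | OC[C@@](C)(O)CCO | intermediate
3 | 2-[(4S)-2,2,4-trimethyl-1,3-dioxolan-4-yl]ethan-1-ol | CC1(C)OC[C@](C)(CCO)O1 | intermediate
4 | (4S)-4-(2-chloroethyl)-2,2,4-trimethyl-1,3-dioxolane | CC1(C)OC[C@](C)(CCCl)O1 | intermediate
5 | (2S)-4-chloro-2-methylbutane-1,2-diol | OC[C@@](C)(O)CCCl | intermediate
6 | (2S)-4-chloro-2-methyl-1,2-bis(triethylsilyloxy)butane | CC[Si](CC)(CC)OC[C@@](C)(O[Si](CC)(CC)CC)CCCl | intermediate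
7 | (2S)-4-chloro-2-methyl-2-(triethylsilyloxy)butanal | O=C[C@@](C)(O[Si](CC)(CC)CC)CCCl | intermediate
8 | 3-bromobut-3-en-1-ol | OCCC(Br)=C | starting material
9 | 2,4-dibromobut-1-ene | BrCCC(Br)=C | intermediate
10 | (3-bromobut-3-en-1-yl)triphenylphosphonium bromide | C=C(Br)CC[P+](c1ccccc1)(c1ccccc1)c1ccccc1.[Br-] | intermediate
11 | (3-bromobut-3-en-1-ylidene)triphenylphosphorane (ylide) | C=C(Br)CC=P(c1ccccc1)(c1ccccc1)c1ccccc1 | intermediate
12 | (4Z,6S)-2-bromo-8-chloro-6-methyl-6-(triethylsilyloxy)octa-1,4-diene | C=C(Br)C/C=C\[C@@](C)(O[Si](CC)(CC)CC)CCCl | intermediate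
13 | 2-[(4Z,6S)-8-chloro-6-methyl-6-(triethylsilyloxy)octa-1,4-dien-2-yl]-4,4,5,5-tetramethyl-1,3,2-dioxaborolane | C=C(B1OC(C)(C)C(C)(C)O1)C/C=C\[C@@](C)(O[Si](CC)(CC)CC)CCCl | intermediate
14 | furan-2(5H)-one | O=C1OCC=C1 | starting material
15 | (4R)-4-[(4Z,6S)-8-chloro-6-methyl-6-(triethylsilyloxy)octa-1,4-dien-2-yl]oxolan-2-one | O=C1C[C@@H](CO1)C(=C)C/C=C\[C@@](C)(O[Si](CC)(CC)CC)CCCl | intermediate
16 | (4R)-4-[(4Z,6S)-8-iodo-6-methyl-6-(triethylsilyloxy)octa-1,4-dien-2-yl]oxolan-2-one | O=C1C[C@@H](CO1)C(=C)C/C=C\[C@@](C)(O[Si](CC)(CC)CC)CCI | intermediate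
17 | lithium enolate of 16 | [Li]OC1=C[C@@H](CO1)C(=C)C/C=C\[C@@](C)(O[Si](CC)(CC)CC)CCI | intermediate
18 | (3aR,6Z,8S,10aS)-8-methyl-4-methylidene-8-(triethylsilyloxy)-3,3a,4,5,8,9,10,10a-octahydro-1H-cyclonona[c]furan-1-one (trans-fused lactone) | C=C1C/C=C\[C@@](C)(O[Si](CC)(CC)CC)CC[C@H]2[C@H]1COC2=O | intermediate
19 | 3-methylbut-2-enal | CC(C)=CC=O | starting material
20 | (1E)-1-iodo-4-methylpenta-1,3-diene | CC(C)=C/C=C/I | intermediate
21 | [(1E)-4-methylpenta-1,3-dien-1-yl]lithium | CC(C)=C/C=C/[Li] | intermediate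
22 | (2E)-1-[(1S,2R,5Z,7S)-2-(hydroxymethyl)-7-methyl-3-methylidene-7-(triethylsilyloxy)cyclonon-5-en-1-yl]-5-methylhexa-2,4-dien-1-one | C=C1C/C=C\[C@@](C)(O[Si](CC)(CC)CC)CC[C@@H]([C@H]1CO)C(=O)/C=C/C=C(C)C | intermediate
23 | (2E)-5-methyl-1-[(1S,2R,5Z,7S)-7-methyl-3-methylidene-7-(triethylsilyloxy)-2-[(triethylsilyloxy)methyl]cyclonon-5-en-1-yl]hexa-2,4-dien-1-one | C=C1C/C=C\[C@@](C)(O[Si](CC)(CC)CC)CC[C@@H]([C@H]1CO[Si](CC)(CC)CC)C(=O)/C=C/C=C(C)C | intermediate
24 | (2R)-2-[(1S,2R,5Z,7S)-7-methyl-3-methylidene-7-(triethylsilyloxy)-2-[(triethylsilyloxy)methyl]cyclonon-5-en-1-yl]-2-[(1E)-4-methylpenta-1,3-dien-1-yl]oxirane | C=C1C/C=C\[C@@](C)(O[Si](CC)(CC)CC)CC[C@@H]([C@H]1CO[Si](CC)(CC)CC)[C@@]2(CO2)/C=C/C=C(C)C | intermediate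
25 | (2R)-2-[(1S,2R,5Z,7S)-2-(hydroxymethyl)-7-methyl-3-methylidene-7-(triethylsilyloxy)cyclonon-5-en-1-yl]-2-[(1E)-4-methylpenta-1,3-dien-1-yl]oxirane | C=C1C/C=C\[C@@](C)(O[Si](CC)(CC)CC)CC[C@@H]([C@H]1CO)[C@@]2(CO2)/C=C/C=C(C)C | intermediate
26 | [(1R,3aR,6Z,8S,10aS)-8-methyl-4-methylidene-1-[(1E)-4-methylpenta-1,3-dien-1-yl]-8-(triethylsilyloxy)-3,3a,4,5,8,9,10,10a-octahydro-1H-cyclonona[c]furan-1-yl]methanol | C=C1C/C=C\[C@@](C)(O[Si](CC)(CC)CC)CC[C@H]2[C@H]1CO[C@@]2(/C=C/C=C(C)C)CO | intermediate
27 | (1R,3aR,6Z,8S,10aS)-1-(hydroxymethyl)-8-methyl-4-methylidene-1-[(1E)-4-methylpenta-1,3-dien-1-yl]-3,3a,4,5,8,9,10,10a-octahydro-1H-cyclonona[c]furan-8-ol | C=C1C/C=C\[C@@](C)(O)CC[C@H]2[C@H]1CO[C@@]2(/C=C/C=C(C)C)CO | intermediate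
28 | [(1R,3aR,6Z,8S,10aS)-8-hydroxy-8-methyl-4-methylidene-1-[(1E)-4-methylpenta-1,3-dien-1-yl]-3,3a,4,5,8,9,10,10a-octahydro-1H-cyclonona[c]furan-1-yl]methyl hexadecanoate (CNP0150666.1) | C=C1C/C=C\[C@@](C)(O)CC[C@H]2[C@H]1CO[C@@]2(/C=C/C=C(C)C)COC(=O)CCCCCCCCCCCCCCC | target

**Step count**
Total: 20 steps. Longest linear sequence: 17 steps from 1 (steps 1–6, 9–13, 15–20).

**Steps most likely to fail**

Step 13. The medium-ring closure is slow, so intermolecular alkylation and Claisen-type self-condensation of the short-lived lithium enolate, or base-induced loss of HI, may outrun cyclisation. The fallback sets out from 15 and returns at 18; it gives the α-carbon a sulfonyl group so that the same bond is closed by a long-lived, stabilised carbanion under reversible deprotonation. Chloro lactone 15 is treated with LiHMDS (2 equiv) and benzenesulfonyl fluoride in THF at −78 °C to give the α-phenylsulfonyl chloro lactone F1 (both α-epimers). Sodium iodide in butanone gives the α-phenylsulfonyl iodo lactone F2. Cs2CO3 in DMF at high dilution and 60 °C then closes the C10–C10a bond to the 10a-phenylsulfonyl bicyclic lactone F3. Reductive desulfonylation with SmI2 in THF–MeOH at −78 °C, protonation of the samarium enolate and, if needed, DBU equilibration of the ring fusion deliver 18.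

Step 17. Facial selectivity in the ylide addition may be poor or even reversed, since the two ring carbons flanking the controlling stereocentre differ only in branching. The fallback sets out from 23 and returns at 26; it makes the configuration at the oxirane carbon irrelevant by closing each epimer in the stereochemical mode that suits it. The epimeric oxirane F4 formed beside 24 is separated, and its primary silyl ether is cleaved with TBAF/AcOH as in step 18 to the epimeric epoxy alcohol F5. F5 is cyclised with catalytic camphorsulfonic acid in CH2Cl2 at −40 °C. This acid-catalysed 5-exo opening at the dienylic carbon proceeds with inversion and so gives the same oxolane 26 that 25 gives with retention under palladium; fluoride then leads to 27 as in step 19.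

Step 19. The η3-allyl intermediate may lose configuration by π–σ–π isomerisation before it is trapped, eliminate a β-hydrogen to a trienol, or be attacked at a remote terminus of the pentadienyl system. The fallback sets out from 24 and returns at 28; it closes the oxolane at the primary carbon instead, so that no bond to the quaternary carbon is broken. Oxirane 24 is opened at its CH2 terminus with caesium hexadecanoate and hexadecanoic acid in DMF at 80 °C to the tertiary alcohol hexadecanoate F6. Buffered TBAF (AcOH, THF, 0 °C) frees the primary alcohol to give diol F7. TsCl/pyridine/DMAP converts it into the primary tosylate F8, which on warming to 40 °C is displaced by the tertiary hydroxyl in a 5-exo-tet Williamson closure to the silyl-protected ester F9. Buffered TBAF at room temperature then removes the tertiary silyl ether and gives 28.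

**Further compounds**
F1 | step 13 | (4R)-4-[(4Z,6S)-8-chloro-6-methyl-6-(triethylsilyloxy)octa-1,4-dien-2-yl]-3-(phenylsulfonyl)oxolan-2-one (both C3 epimers) | O=C1C(S(=O)(=O)c2ccccc2)[C@@H](CO1)C(=C)C/C=C\[C@@](C)(O[Si](CC)(CC)CC)CCCl
F2 | step 13 | (4R)-4-[(4Z,6S)-8-iodo-6-methyl-6-(triethylsilyloxy)octa-1,4-dien-2-yl]-3-(phenylsulfonyl)oxolan-2-one (both C3 epimers) | O=C1C(S(=O)(=O)c2ccccc2)[C@@H](CO1)C(=C)C/C=C\[C@@](C)(O[Si](CC)(CC)CC)CCI
F3 | step 13 | (3aR,6Z,8S)-8-methyl-4-methylidene-10a-(phenylsulfonyl)-8-(triethylsilyloxy)-3,3a,4,5,8,9,10,10a-octahydro-1H-cyclonona[c]furan-1-one (ring fusion unassigned) | C=C1C/C=C\[C@@](C)(O[Si](CC)(CC)CC)CCC2(S(=O)(=O)c3ccccc3)[C@H]1COC2=O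
F4 | step 17 | (2S)-2-[(1S,2R,5Z,7S)-7-methyl-3-methylidene-7-(triethylsilyloxy)-2-[(triethylsilyloxy)methyl]cyclonon-5-en-1-yl]-2-[(1E)-4-methylpenta-1,3-dien-1-yl]oxirane | C=C1C/C=C\[C@@](C)(O[Si](CC)(CC)CC)CC[C@@H]([C@H]1CO[Si](CC)(CC)CC)[C@]2(CO2)/C=C/C=C(C)C
F5 | step 17 | (2S)-2-[(1S,2R,5Z,7S)-2-(hydroxymethyl)-7-methyl-3-methylidene-7-(triethylsilyloxy)cyclonon-5-en-1-yl]-2-[(1E)-4-methylpenta-1,3-dien-1-yl]oxirane | C=C1C/C=C\[C@@](C)(O[Si](CC)(CC)CC)CC[C@@H]([C@H]1CO)[C@]2(CO2)/C=C/C=C(C)C
F6 | step 19 | (2R,3E)-2-hydroxy-6-methyl-2-[(1S,2R,5Z,7S)-7-methyl-3-methylidene-7-(triethylsilyloxy)-2-[(triethylsilyloxy)methyl]cyclonon-5-en-1-yl]hepta-3,5-dien-1-yl hexadecanoate | C=C1C/C=C\[C@@](C)(O[Si](CC)(CC)CC)CC[C@@H]([C@H]1CO[Si](CC)(CC)CC)[C@@](O)(COC(=O)CCCCCCCCCCCCCCC)/C=C/C=C(C)C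
F7 | step 19 | (2R,3E)-2-hydroxy-2-[(1S,2R,5Z,7S)-2-(hydroxymethyl)-7-methyl-3-methylidene-7-(triethylsilyloxy)cyclonon-5-en-1-yl]-6-methylhepta-3,5-dien-1-yl hexadecanoate | C=C1C/C=C\[C@@](C)(O[Si](CC)(CC)CC)CC[C@@H]([C@H]1CO)[C@@](O)(COC(=O)CCCCCCCCCCCCCCC)/C=C/C=C(C)C
F8 | step 19 | (2R,3E)-2-hydroxy-6-methyl-2-[(1S,2R,5Z,7S)-7-methyl-3-methylidene-2-[(4-methylphenylsulfonyloxy)methyl]-7-(triethylsilyloxy)cyclonon-5-en-1-yl]hepta-3,5-dien-1-yl hexadecanoate | C=C1C/C=C\[C@@](C)(O[Si](CC)(CC)CC)CC[C@@H]([C@H]1COS(=O)(=O)c2ccc(C)cc2)[C@@](O)(COC(=O)CCCCCCCCCCCCCCC)/C=C/C=C(C)C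
F9 | step 19 | [(1R,3aR,6Z,8S,10aS)-8-methyl-4-methylidene-1-[(1E)-4-methylpenta-1,3-dien-1-yl]-8-(triethylsilyloxy)-3,3a,4,5,8,9,10,10a-octahydro-1H-cyclonona[c]furan-1-yl]methyl hexadecanoate | C=C1C/C=C\[C@@](C)(O[Si](CC)(CC)CC)CC[C@H]2[C@H]1CO[C@@]2(/C=C/C=C(C)C)COC(=O)CCCCCCCCCCCCCCC
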